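## Structural features

Prosogerin D is a flavone. Benzo ring A is fused along C4a–C8a to 4-pyranone ring C (O1, C2, C3, C4), and the 3,4,5-trimethoxyphenyl ring B is attached to C2 by a single bond. Ring A carries a methoxy group at C6 and a free hydroxyl at C7, so O1 lies para to the C6 methoxy group and C4a lies para to the C7 oxygen. The target has no stereocenter, so every sp3 center made on the way is temporary and may be racemic. The fragile points are the four aryl methyl ethers, which must outlive the unmasking of the single phenol, the base-sensitive pyranone (hydroxide opens it at C2) and the C2=C3 bond, which can be over-reduced. The real difficulty is regiochemical: the two ring A oxygens must be told apart, and ring C must be annulated at the correct one of the two ortho carbons of a 3,4-dioxygenated phenol, with C4 at the ketone level and C2=C3 unsaturated. The key step exploits the fact that the chain O1–C2–C3–C4 is the O–CH(aryl)–C≡C unit of an aryl propargyl ether. The ring A phenol oxygen is O1, the propargylic carbon bearing ring B is C2, the alkyne carbons are C3 and C4, and C4a is the unsubstituted ortho carbon para to the C7 oxygen. A chlorine on the alkyne terminus travels to C4 and stores the ketone oxidation level there.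

## Logic of the disconnections

17 to 16. A benzyl group is put back on the C7 oxygen (the O–CH2Ph bond is the one cleaved forward). The C7 oxygen must be masked from the start so that the ring A building block has exactly one free phenol and so that this oxygen acts as a para donor in the ring-forming step. The gain is an endgame whose only chemoselectivity question is benzyl against methyl ether. The forward step must cleave O–CH2Ph without reducing C2=C3 or C4=O.

16 to 14. The C2=C3 double bond is returned to C2–H/C3–H; forward this is a dehydrogenation that passes through 15. The cut is made here because the ring-forming step delivers C2 as an sp3 carbon. The gain is that 14 is the direct hydrolysis product of the key-step product. The oxidant must tolerate two electron-rich arenes and a benzyl ether.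

14 to 13. The C4 carbonyl is exchanged for a C3=C4 double bond with chlorine on C4. A vinyl chloride is what a chloroalkyne leaves behind, and it already sits at the ketone oxidation level, so no separate oxidation at C4 is needed. The forward hydrolysis must be mild enough for the benzylic C2–O1 bond and the benzyl ether.

13 to 9. The C4–C4a bond is cut and C3=C4 becomes an alkyne again. The O1–C2 bond is drawn intact in 9, although the forward cascade breaks it and makes it again (through 10, 11 and 12). This single cut removes ring C and one skeletal C–C bond and leaves an acyclic aryl propargyl ether. The forward step must select the ortho carbon para to the benzyloxy group, must rearrange before the doubly activated C–O bond ionises, and must close to the chromene and not to a benzofuran.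

9 to 7. The C–Cl bond at the alkyne terminus is cut; forward it is formed through 8. A terminal alkyne is the robust partner for ether formation. The chlorine is best delivered to a carbanion: electrophilic chlorination could attack the most electron-rich ring A carbon, the very one that must stay free to become C4a. The base must remove only the sp C–H.

7 to 3 and 6. The O1–C2 ether bond is cut. This is the most convergent cut, giving a ring A phenol and a ring B alcohol that already holds C2, C3 and C4. The forward step must O-alkylate at a secondary benzylic–propargylic carbon without C-alkylation of the phenol and without allenyl ether formation.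

3 to 1 and 2. The C2–C3 bond between carbinol carbon and alkyne is cut, which leads to two commercial compounds. The forward step needs only clean 1,2-addition to a non-enolisable aldehyde.

6 to 4 (through 5). The aryl C–O bond of the phenol is exchanged for an aryl–CHO bond. The 1,3,4-oxygen pattern with two different ethers is readily bought as the aldehyde but not as the phenol. In the forward oxidation, aryl migration must beat hydride migration, and both ethers must survive the peracid.

## Other disconnections considered

Alternative 1: Ring A is removed by cutting C4a–C5 and C8–C8a, keeping rings C and B. Forward, the pyranone ester A1 would act as dienophile through its ketone- and ester-activated C2=C3 bond towards silyloxydiene A2 under ZnCl2 promotion, giving the cis-fused adduct A3 with the enol ether oxygen at C7.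
- In its favour: the nucleophilic diene terminus should bond to the β-carbon of the enone ester, so the C7 oxygen is placed reliably. On regiochemical certainty of the key bond formation it is the equal of the chosen plan or better.
- Also in its favour: ring C is at the flavone oxidation level from the outset, so neither vinyl chloride hydrolysis nor C2–C3 dehydrogenation is needed. On that point it is better.
- Against it: A3 holds only one of the two ring A oxygens. It would still need C6 oxygenation (Rubottom-type oxidation of the enol ether), methylation of the C6 oxygen in the presence of the C7 oxygen, loss of the angular ester (dealkoxycarbonylation of a β-keto ester) and removal of two further pairs of hydrogens to aromatise ring A.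
- Against it on structure: it builds a benzene ring that can be bought with its oxygens already differentiated, and it creates two stereocenters (C4a, C8a) only to erase them.
- On step economy: preparing A1 plus at least five operations after the cycloaddition should exceed the eight steps of the chosen route. The aromatisation sequence is also harder to predict than a thermal pericyclic cascade.

Alternative 2: Ring A is assembled by cutting C5–C6, C4a–C8a and C8–C8a. Forward, heating the alkenyl carbene complex A4 (zerovalent chromium) with the terminal alkyne of diyne A5 would trigger alkyne insertion, CO insertion and ring closure to phenol A6. The carbene carbon becomes C6 (OMe), the CO carbon becomes C8a (the free OH, later O1), and the larger alkyne substituent lands ortho to that hydroxyl.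
- In its favour: all three ring A oxygens arrive differentiated and their positions follow from the connectivity of the reagents, with no choice between two ortho carbons. On regiochemical certainty it is better than the chosen plan.
- Also in its favour: C4 is oxygenated from the start and C2–C3 is an alkyne at the flavone oxidation level, so no dehydrogenation is needed. On oxidation-state economy it is better as well.
- Against it: it needs stoichiometric chromium carbonyl chemistry, and the α-alkoxyvinyl carbene complex A4 takes several steps to make.
- Against it on mechanism: the cascade has more branch points (cyclobutenone or furan formation, reaction at the internal aryl alkyne of A5), and the electron-rich phenol A6 could be oxidised towards a quinone on release from the metal.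
- On step economy: A6 would still need desilylation, oxidation to the ynone, 6-endo oxa-Michael closure (with 5-exo closure to an aurone as competitor) and loss of the tert-butyl group. The total is therefore not expected to be shorter than the chosen eight steps.

Alternative 3: Only the O1–C8a bond is cut. Forward, anodic oxidation of diketone phenol A7 (graphite anode, undivided cell, hexafluoroisopropanol with Bu4NBF4) would oxidise the phenol whose hydroxyl becomes the C6 oxygen. The diketone enol oxygen would attack the para carbon (C8a), and loss of a proton would restore aromaticity to give A8 with 6-OH and 7-OBn. O-Methylation of A8 would give 16, and the plan would then merge with the chosen route at its last step.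
- In its favour: A7 is two or three steps from an acetophenone and a benzoate ester, so the whole route would be about five steps. On step economy it is better than the chosen plan.
- Also in its favour: it needs no halogen, no prefunctionalised C8a, no heating and no chemical oxidant, so it is better on atom economy too. Ring C is formed directly at the chromone level, and it uses a purchased ring A just as the chosen plan does.
- Against it: C–O bond formation at an unsubstituted arene carbon ortho to an acyl group by anodic phenol oxidation is not an established flavone ring closure.
- Against it on selectivity: the acyl group deactivates ring A, and the other ortho carbon of the ketone is also within reach of the enol oxygen.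
- Against it on chemoselectivity: the diketone enol, the trimethoxyphenyl ring and above all A8, a more electron-rich phenol than A7, are oxidisable in the same potential range, so over-oxidation and dimerisation are real threats.
- Overall: this is the shortest plan but the least secured in mechanism, whereas each step of the chosen plan has a known reaction type behind it.

Key step: step 5

Remark: compound 4 is taken as a catalogue compound (it is otherwise one O-benzylation of isovanillin away). All compounds with sp3 stereocenters are racemates, which is without consequence because the target has none. The atom mapping of 9 and 13 onto the target (phenol oxygen to O1, OMe para to it at C6, OBn at C7) was checked and needs no structural correction.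

## Route

Step 1
Reactants: 1 3,4,5-trimethoxybenzaldehyde; 2 ethynylmagnesium bromide
Product: 3 1-(3,4,5-trimethoxyphenyl)prop-2-yn-1-ol (racemic)
Conditions: 2 (1.3 equiv, 0.5 M in THF), THF, 0 °C to rt; aq NH4Cl
Reagents that add atoms: none
Why: Grignard 1,2-addition of an alkynyl nucleophile to a non-enolisable aromatic aldehyde; the new carbinol center forms as a racemate, which is acceptable because this carbon ends as sp2 C2.

Step 2
Reactants: 4 3-(benzyloxy)-4-methoxybenzaldehyde
Product: 6 3-(benzyloxy)-4-methoxyphenol, via 3-(benzyloxy)-4-methoxyphenyl formate 5 (not isolated)
Conditions: mCPBA (1.3 equiv), CH2Cl2, 0 °C to rt; then NaOH, MeOH/H2O, rt; aq HCl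
Reagents that add atoms: mCPBA (3-chloroperoxybenzoic acid), O=C(OO)c1cccc(Cl)c1
Why: Baeyer–Villiger (Dakin-type) oxidation in which the electron-rich aryl group migrates in preference to hydrogen, followed by saponification of formate 5 in the same flask; benzyl and methyl ethers are inert to peracid and dilute base.

Step 3
Reactants: 3 1-(3,4,5-trimethoxyphenyl)prop-2-yn-1-ol; 6 3-(benzyloxy)-4-methoxyphenol
Product: 7 2-(benzyloxy)-1-methoxy-4-{[1-(3,4,5-trimethoxyphenyl)prop-2-yn-1-yl]oxy}benzene (racemic)
Conditions: PPh3 (1.3 equiv), DIAD (1.3 equiv), THF, 0 °C to rt
Reagents that add atoms: none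
Why: Mitsunobu etherification: the phenol (pKa about 10) displaces the alkoxyphosphonium group at the secondary benzylic–propargylic carbon, which has no β-hydrogen and so cannot eliminate; inversion is irrelevant for a racemate.

Step 4
Reactants: 7 2-(benzyloxy)-1-methoxy-4-{[1-(3,4,5-trimethoxyphenyl)prop-2-yn-1-yl]oxy}benzene
Product: 9 2-(benzyloxy)-4-{[3-chloro-1-(3,4,5-trimethoxyphenyl)prop-2-yn-1-yl]oxy}-1-methoxybenzene (racemic), via lithium acetylide 8 (not isolated)
Conditions: n-BuLi (1.05 equiv), THF, −78 °C; then NCS (1.2 equiv), −78 to 0 °C; H2O
Reagents that add atoms: N-chlorosuccinimide, O=C1CCC(=O)N1Cl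
Why: Deprotonation of the terminal alkyne and chlorine transfer from NCS to acetylide 8, a standard route to 1-chloroalkynes; one equivalent of base at −78 °C leaves the propargylic C–H alone, and chlorine never meets ring A as an electrophile, so the carbon that must become C4a stays unsubstituted.

Step 5
Reactants: 9 2-(benzyloxy)-4-{[3-chloro-1-(3,4,5-trimethoxyphenyl)prop-2-yn-1-yl]oxy}-1-methoxybenzene
Product: 13 7-(benzyloxy)-4-chloro-6-methoxy-2-(3,4,5-trimethoxyphenyl)-2H-chromene (racemic), via allenyl cyclohexadienone 10 (not isolated), via 2-allenylphenol 11 (not isolated), via ortho-quinone methide 12 (not isolated)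
Conditions: PhNEt2 (0.05 M, degassed), 185 °C, Ar, sealed tube
Reagents that add atoms: none
Why: Thermal aryl propargyl ether Claisen cascade: a [3,3]-sigmatropic shift breaks the O–CH(aryl) bond of 9 and joins the chlorine-bearing alkyne carbon to the free ortho carbon (future C4a), giving dienone 10, which tautomerises to phenol 11. A 1,5-hydrogen shift from the phenolic oxygen to the central allene carbon then gives ortho-quinone methide 12 with its vinyl arm syn to the carbonyl oxygen. Ring C is closed by a thermally allowed disrotatory six-electron oxa-electrocyclisation of the 1-oxatriene in 12, which makes O1–C2 again and restores the aromaticity of ring A. The closest known reaction type is the thermal rearrangement of aryl propargyl ethers and aryl 3-chloropropargyl ethers to 2H-chromenes and 4-chloro-2H-chromenes in N,N-dialkylanilines. The one new stereocenter, C2, is not controlled: 9 is racemic and the cascade passes through planar 12, so 13 should form as a racemate, and C2 becomes trigonal in step 7. The selectivity needed is regiochemical: the new C–C bond must form at the ortho carbon para to the benzyloxy group and not at the carbon flanked by two oxygens; the buttressed benzyloxy group shields the latter and the para oxygen donor activates the former, in line with the known preference of 3,4-dialkoxyphenyl propargyl ethers for 6,7-dialkoxychromenes. The weakly basic, non-nucleophilic solvent scavenges traces of acid that would ionise the benzylic–propargylic C–O bond and avoids the stronger bases that divert 11 to benzofurans, and the aryl group on the propargylic carbon should let the shift run below the temperature that primary propargyl ethers need.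

Step 6
Reactants: 13 7-(benzyloxy)-4-chloro-6-methoxy-2-(3,4,5-trimethoxyphenyl)-2H-chromene
Product: 14 7-(benzyloxy)-6-methoxy-2-(3,4,5-trimethoxyphenyl)-2,3-dihydro-4H-chromen-4-one (racemic)
Conditions: TFA/H2O (9:1), rt to 40 °C
Reagents that add atoms: water, O
Why: Acid hydrolysis of an α-aryl vinyl chloride: protonation at C3 gives a C4 cation stabilised by chlorine, by O1 (ortho) and by the C7 oxygen (para), water adds at C4 and HCl is lost to reveal the ketone; this is the known conversion of 4-chloro-2H-chromenes into chroman-4-ones.

Step 7
Reactants: 14 7-(benzyloxy)-6-methoxy-2-(3,4,5-trimethoxyphenyl)-2,3-dihydro-4H-chromen-4-one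
Product: 16 7-(benzyloxy)-6-methoxy-2-(3,4,5-trimethoxyphenyl)-4H-chromen-4-one, via 3-iodoflavanone 15 (not isolated)
Conditions: I2 (10 mol %), DMSO, 125 °C
Reagents that add atoms: none
Why: Iodine/DMSO dehydrogenation of a flavanone: iodination at C3 through the enol gives 15, loss of HI creates C2=C3, and DMSO reoxidises HI to I2 so that iodine is catalytic; benzyl and methyl aryl ethers are compatible with these conditions.

Step 8
Reactants: 16 7-(benzyloxy)-6-methoxy-2-(3,4,5-trimethoxyphenyl)-4H-chromen-4-one
Product: 17 Prosogerin D, 7-hydroxy-6-methoxy-2-(3,4,5-trimethoxyphenyl)-4H-chromen-4-one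
Conditions: H2 (1 atm), Pd/C (10 wt %), EtOAc/MeOH, rt
Reagents that add atoms: none
Why: Catalytic hydrogenolysis of a benzyl aryl ether; at 1 atm and rt the conjugated C2=C3 bond of the chromone, the C4 carbonyl and the four methyl ethers should be retained if the reaction is stopped after one equivalent of hydrogen.

## Compound list

1 | 3,4,5-trimethoxybenzaldehyde | COc1cc(C=O)cc(OC)c1OC | starting material
2 | ethynylmagnesium bromide | C#C[Mg]Br | starting material
3 | 1-(3,4,5-trimethoxyphenyl)prop-2-yn-1-ol (racemic) | C#CC(O)c1cc(OC)c(OC)c(OC)c1 | intermediate
4 | 3-(benzyloxy)-4-methoxybenzaldehyde | COc1ccc(C=O)cc1OCc1ccccc1 | starting material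
5 | 3-(benzyloxy)-4-methoxyphenyl formate (not isolated) | COc1ccc(OC=O)cc1OCc1ccccc1 | intermediate
6 | 3-(benzyloxy)-4-methoxyphenol | COc1ccc(O)cc1OCc1ccccc1 | intermediate
7 | 2-(benzyloxy)-1-methoxy-4-{[1-(3,4,5-trimethoxyphenyl)prop-2-yn-1-yl]oxy}benzene (racemic) | COc1ccc(OC(C#C)c2cc(OC)c(OC)c(OC)c2)cc1OCc1ccccc1 | intermediate
8 | lithium 3-[3-(benzyloxy)-4-methoxyphenoxy]-3-(3,4,5-trimethoxyphenyl)prop-1-yn-1-ide (racemic, not isolated) | COc1ccc(OC(C#C[Li])c2cc(OC)c(OC)c(OC)c2)cc1OCc1ccccc1 | intermediate
9 | 2-(benzyloxy)-4-{[3-chloro-1-(3,4,5-trimethoxyphenyl)prop-2-yn-1-yl]oxy}-1-methoxybenzene (racemic) | COc1ccc(OC(C#CCl)c2cc(OC)c(OC)c(OC)c2)cc1OCc1ccccc1 | intermediate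
10 | 3-(benzyloxy)-6-[1-chloro-3-(3,4,5-trimethoxyphenyl)propa-1,2-dien-1-yl]-4-methoxycyclohexa-2,4-dien-1-one (racemic, diastereomer mixture, not isolated) | O=C1C=C(OCc2ccccc2)C(OC)=CC1C(Cl)=C=Cc1cc(OC)c(OC)c(OC)c1 | intermediate
11 | 5-(benzyloxy)-2-[1-chloro-3-(3,4,5-trimethoxyphenyl)propa-1,2-dien-1-yl]-4-methoxyphenol (racemic allene, not isolated) | COc1cc(C(Cl)=C=Cc2cc(OC)c(OC)c(OC)c2)c(O)cc1OCc1ccccc1 | intermediate
12 | (6E)-3-(benzyloxy)-6-[1-chloro-3-(3,4,5-trimethoxyphenyl)prop-2-en-1-ylidene]-4-methoxycyclohexa-2,4-dien-1-one (vinyl arm syn to the carbonyl; styryl C=C geometry not defined, not isolated) | Cl/C(C=Cc2cc(OC)c(OC)c(OC)c2)=C1\C=C(OC)C(OCc2ccccc2)=CC1=O | intermediate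
13 | 7-(benzyloxy)-4-chloro-6-methoxy-2-(3,4,5-trimethoxyphenyl)-2H-chromene (racemic) | COc1cc2c(cc1OCc1ccccc1)OC(c1cc(OC)c(OC)c(OC)c1)C=C2Cl | intermediate
14 | 7-(benzyloxy)-6-methoxy-2-(3,4,5-trimethoxyphenyl)-2,3-dihydro-4H-chromen-4-one (racemic) | COc1cc2c(cc1OCc1ccccc1)OC(c1cc(OC)c(OC)c(OC)c1)CC2=O | intermediate
15 | 7-(benzyloxy)-3-iodo-6-methoxy-2-(3,4,5-trimethoxyphenyl)-2,3-dihydro-4H-chromen-4-one (racemic, relative configuration at C2/C3 not defined, not isolated) | COc1cc2c(cc1OCc1ccccc1)OC(c1cc(OC)c(OC)c(OC)c1)C(I)C2=O | intermediate
16 | 7-(benzyloxy)-6-methoxy-2-(3,4,5-trimethoxyphenyl)-4H-chromen-4-one | COc1cc2c(=O)cc(-c3cc(OC)c(OC)c(OC)c3)oc2cc1OCc1ccccc1 | intermediate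
17 | Prosogerin D, 7-hydroxy-6-methoxy-2-(3,4,5-trimethoxyphenyl)-4H-chromen-4-one | COc1cc2c(=O)cc(-c3cc(OC)c(OC)c(OC)c3)oc2cc1O | target

## Step count and least certain steps

Total step count: 8. Longest linear sequence: 7 steps (steps 2 to 8 from 4; equally steps 1 and 3 to 8 from 1).

Step 5 (key step). The most likely failures are:
- bond formation at the ortho carbon lying between the two oxygens, because the regiochemical bias is steric and electronic and not absolute;
- heterolysis of the benzylic–propargylic C–O bond at 185 °C before the sigmatropic shift;
- 5-exo closure of the phenol onto the allene towards a benzofuran.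

Fallback: a classical chalcone route that sets out from 6 and 1 and returns at 16. Phenol 6 is C-acetylated ortho to the hydroxyl and para to the benzyloxy group (Ac2O, BF3·OEt2, Friedel–Crafts/Fries type) to give 1-[4-(benzyloxy)-2-hydroxy-5-methoxyphenyl]ethan-1-one F1. Claisen–Schmidt condensation of F1 with 1 (KOH, EtOH, rt) gives (2E)-1-[4-(benzyloxy)-2-hydroxy-5-methoxyphenyl]-3-(3,4,5-trimethoxyphenyl)prop-2-en-1-one F2. Oxidative cyclisation of F2 with I2 (cat.) in DMSO at 125 °C gives 16, and step 8 follows.

Step 3. The most likely failure is ionisation of the activated alkoxyphosphonium intermediate, because the carbinol is both benzylic and propargylic. This would lead to C-alkylation of the electron-rich phenol or to attack at the alkyne terminus (allenyl ether formation) in place of clean O-alkylation.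

Fallback: copper-catalysed propargylic substitution, setting out from 3 and returning at 7. Alcohol 3 is converted with methyl chloroformate and pyridine into methyl 1-(3,4,5-trimethoxyphenyl)prop-2-yn-1-yl carbonate F3. F3 reacts with phenol 6 under monovalent copper catalysis (Cu(MeCN)4PF6, a 2,6-bis(oxazolinyl)pyridine ligand, iPr2NEt, MeOH, 0 °C) through a copper allenylidene that the phenol attacks at the propargylic carbon, giving 7.

Step 4. The most likely failure is deprotonation of the propargylic C–H (flanked by oxygen, aryl and alkyne) alongside acetylide formation. That would open Wittig-type rearrangement or alkyne-to-allene isomerisation; incomplete chlorine transfer is the lesser concern.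

Fallback: the chlorine is carried from the start, setting out from 1 and 6 and returning at 9. Lithium chloroacetylide F4 is generated in the flask from (Z)-1,2-dichloroethene and MeLi (2 equiv, Et2O, 0 °C) and added to 1 to give 3-chloro-1-(3,4,5-trimethoxyphenyl)prop-2-yn-1-ol F5. Mitsunobu coupling of F5 with 6 then gives 9 without strong base ever meeting the ether. The betaine is preformed from PPh3 and DIAD so that no free phosphine meets the chloroalkyne.

Step 6. The most likely failure is acid-induced opening of the benzylic C2–O1 bond with oligomerisation, or partial loss of the benzyl group in TFA. Partial debenzylation is harmless because such material converges on 17 in steps 7 and 8. Opening of 14 to chalcone F2 is also harmless, because step 7 converts F2 into 16 as well.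

Fallback: oxidise first and hydrolyse afterwards, setting out from 13 and returning at 16, which bypasses 14 and step 7. Hydride abstraction from C2 of 13 with Ph3CBF4 (MeCN, rt) gives 7-(benzyloxy)-4-chloro-6-methoxy-2-(3,4,5-trimethoxyphenyl)chromenylium tetrafluoroborate F6. Stirring F6 with water adds water at C4 and expels chloride to give 16. This is the known hydrolysis of 4-chlorobenzopyrylium salts to chromones.

## Further compounds

F1 | step 5 | 1-[4-(benzyloxy)-2-hydroxy-5-methoxyphenyl]ethan-1-one | COc1cc(C(C)=O)c(O)cc1OCc1ccccc1
F2 | step 5 | (2E)-1-[4-(benzyloxy)-2-hydroxy-5-methoxyphenyl]-3-(3,4,5-trimethoxyphenyl)prop-2-en-1-one | COc1cc(C(=O)/C=C/c2cc(OC)c(OC)c(OC)c2)c(O)cc1OCc1ccccc1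
F3 | step 3 | methyl 1-(3,4,5-trimethoxyphenyl)prop-2-yn-1-yl carbonate (racemic) | C#CC(OC(=O)OC)c1cc(OC)c(OC)c(OC)c1
F4 | step 4 | lithium chloroacetylide | [Li]C#CCl
F5 | step 4 | 3-chloro-1-(3,4,5-trimethoxyphenyl)prop-2-yn-1-ol (racemic) | OC(C#CCl)c1cc(OC)c(OC)c(OC)c1
F6 | step 6 | 7-(benzyloxy)-4-chloro-6-methoxy-2-(3,4,5-trimethoxyphenyl)chromenylium tetrafluoroborate | COc1cc2c(Cl)cc(-c3cc(OC)c(OC)c(OC)c3)[o+]c2cc1OCc1ccccc1.F[B-](F)(F)F
A1 | alternative 1 | methyl 4-oxo-6-(3,4,5-trimethoxyphenyl)-4H-pyran-3-carboxylate | COC(=O)c1coc(-c2cc(OC)c(OC)c(OC)c2)cc1=O
A2 | alternative 1 | 2-(tert-butyldimethylsilyloxy)buta-1,3-diene | C=CC(=C)O[Si](C)(C)C(C)(C)C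
A3 | alternative 1 | methyl 7-(tert-butyldimethylsilyloxy)-4-oxo-2-(3,4,5-trimethoxyphenyl)-5,8-dihydro-4H-chromene-4a(8aH)-carboxylate (cis-fused, racemic, one enantiomer drawn) | COC(=O)[C@]12CC=C(O[Si](C)(C)C(C)(C)C)C[C@H]1OC(c1cc(OC)c(OC)c(OC)c1)=CC2=O
A4 | alternative 2 | pentacarbonyl[(1-tert-butoxyvinyl)(methoxy)carbene]chromium | COC(C(=C)OC(C)(C)C)=[Cr](=C=O)(=C=O)(=C=O)(=C=O)=C=O
A5 | alternative 2 | tert-butyldimethyl{[1-(3,4,5-trimethoxyphenyl)penta-1,4-diyn-3-yl]oxy}silane (racemic) | C#CC(O[Si](C)(C)C(C)(C)C)C#Cc1cc(OC)c(OC)c(OC)c1
A6 | alternative 2 | 5-tert-butoxy-2-[1-(tert-butyldimethylsilyloxy)-3-(3,4,5-trimethoxyphenyl)prop-2-yn-1-yl]-4-methoxyphenol (racemic) | CC(C)(C)Oc1cc(O)c(C(O[Si](C)(C)C(C)(C)C)C#Cc2cc(OC)c(OC)c(OC)c2)cc1OC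
A7 | alternative 3 | 1-[4-(benzyloxy)-3-hydroxyphenyl]-3-(3,4,5-trimethoxyphenyl)propane-1,3-dione | O=C(CC(=O)c1cc(OC)c(OC)c(OC)c1)c1ccc(OCc2ccccc2)c(O)c1
A8 | alternative 3 | 7-(benzyloxy)-6-hydroxy-2-(3,4,5-trimethoxyphenyl)-4H-chromen-4-one | O=c1cc(-c2cc(OC)c(OC)c(OC)c2)oc2cc(OCc3ccccc3)c(O)cc12
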